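**Strategy.** Ring B (C5, C6, C7, C8, C9, C10) carries an exocyclic methylene on C8 and oxygen on C7, and shares the C5–C10 bond with ring A. This is the imprint of an intramolecular [4+2] cycloaddition of an alkoxy vinylallene. The key step folds an acyclic tetraenal and closes both carbocycles at once. The diene C5=C6–C7(OMe)=C8(=C17H2) adds across the (E)-enal C9=C10 under a chiral oxazaborolidinium catalyst, forming C5–C10 and C8–C9 and setting C5, C9 and the quaternary C10. The allene delivers the C8 methylene and a C7 enol ether directly. The C11 peroxide is then introduced by a singlet-oxygen ene reaction and the dioxepine is closed by ring-closing metathesis.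

Key step: step 6

Remark: labdane numbering is used for positions (decalin C1–C10, C17 = methylene carbon on C8, C20 = angular methyl, side chain C11–C16).

Assumption: the hemiperacetal carbon C15 epimerises by ring–chain tautomerism, so its configuration is set thermodynamically in the last step; the (R) form drawn in the target is taken to be the stable one.

Step 1
Reactants: 1 2,2-dimethylpent-4-enal
Product: 2 (1E)-1-iodo-3,3-dimethylhexa-1,5-diene
Conditions: CrCl2 (6 equiv), CHI3 (2 equiv), THF, 0 °C to rt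
Reagents that add atoms: iodoform, [I]C([I])[I]
Why: Takai iodo-olefination of the non-enolisable aldehyde should give the (E)-vinyl iodide, because elimination from the gem-dichromium adduct places iodine trans to the bulky quaternary carbon.

Step 2
Reactants: 2 (1E)-1-iodo-3,3-dimethylhexa-1,5-diene; 3 methyl but-2-ynoate
Product: 5 methyl (2E,8E)-9-iodo-3,7,7-trimethylnona-2,8-dienoate, via B-alkyl-9-BBN borane 4 (not isolated)
Conditions: 9-BBN-H, THF, 0 °C to rt; then 3, CuOAc (5 mol%), P(OPh)3 (10 mol%), t-BuOK (10 mol%), t-BuOH, 1,4-dioxane, 40 °C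
Reagents that add atoms: 9-borabicyclo[3.3.1]nonane, B1C2CCCC1CCC2 (its atoms stay only in 4)
Why: Anti-Markovnikov hydroboration of the unhindered terminal alkene, then copper-catalysed conjugate addition of the alkylborane to the alkynoate (a formal syn-hydroalkylation), should give the (E)-3-methyl-2-enoate with the new chain trans to the ester.

Step 3
Reactants: 5 methyl (2E,8E)-9-iodo-3,7,7-trimethylnona-2,8-dienoate; 6 methoxyallene
Product: 9 methyl (2E,8E)-10-methoxy-3,7,7-trimethyldodeca-2,8,10,11-tetraenoate, via 1-lithio-1-methoxyallene 7 (not isolated), via chloro(1-methoxyallenyl)zinc 8 (not isolated)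
Conditions: 6, n-BuLi, THF, −40 °C; ZnCl2, −40 to 0 °C; then 5, Pd(PPh3)4 (5 mol%), THF, rt
Reagents that add atoms: n-butyllithium, [Li]CCCC (lithium stays only in 7); zinc dichloride, Cl[Zn]Cl (zinc and chlorine stay only in 8)
Why: Negishi coupling of the α-zincated alkoxyallene with the vinyl iodide should retain the (E)-alkene geometry and bond through the oxygen-bearing allene carbon, giving the 1-methoxy-1-vinylallene while the organozinc leaves the ester alone.

Step 4
Reactants: 9 methyl (2E,8E)-10-methoxy-3,7,7-trimethyldodeca-2,8,10,11-tetraenoate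
Product: 10 (2E,8E)-10-methoxy-3,7,7-trimethyldodeca-2,8,10,11-tetraen-1-ol
Conditions: i-Bu2AlH (2.2 equiv), CH2Cl2, −78 °C; aq. KNaC4H4O6
Reagents that add atoms: none
Why: 1,2-Reduction of the conjugated ester with diisobutylaluminium hydride should give the allylic alcohol, and the neutral tartrate work-up spares the acid-labile allenyl enol ether.

Step 5
Reactants: 10 (2E,8E)-10-methoxy-3,7,7-trimethyldodeca-2,8,10,11-tetraen-1-ol
Product: 11 (2E,8E)-10-methoxy-3,7,7-trimethyldodeca-2,8,10,11-tetraenal
Conditions: MnO2 (activated), K2CO3, CH2Cl2, 0 °C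
Reagents that add atoms: none
Why: Allylic oxidation with manganese dioxide under non-acidic conditions should give the (E)-enal without isomerising the trisubstituted alkene; the aldehyde is taken on at once so that no uncatalysed cycloaddition intervenes.

Step 6
Reactants: 11 (2E,8E)-10-methoxy-3,7,7-trimethyldodeca-2,8,10,11-tetraenal
Product: 12 (1R,4aS,8aS)-3-methoxy-5,5,8a-trimethyl-2-methylidene-1,2,4a,5,6,7,8,8a-octahydronaphthalene-1-carbaldehyde
Conditions: 3,3-diphenyl-1-(2-methylphenyl)tetrahydro-1H,3H-pyrrolo[1,2-c][1,3,2]oxazaborole, HNTf2 (20 mol% each; oxazaborole enantiomer chosen for the 1R,4aS,8aS configuration of 12), CH2Cl2 (0.01 M), −78 to −40 °C; Et3N quench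
Reagents that add atoms: none
Why: Coordination of the formyl oxygen to the cationic boron lowers the enal LUMO, and the s-cis diene C5=C6–C7=C8 (vinyl group plus the proximal allene π bond) adds suprafacially across C9=C10 in a concerted, asynchronous intramolecular [4+2] cycloaddition that forms C5–C10 and C8–C9 and leaves the C6=C7 enol ether and the C8=C17 methylene. The closest known reaction types are thermal and Lewis-acid-promoted intramolecular Diels–Alder reactions of alkoxy- and siloxy-vinylallenes and oxazaborolidinium-catalysed enantioselective cycloadditions of trienals. Ring B closes as the cyclohexene of the cycloaddition itself, and ring A closes in the fused (type 1) mode through a chair-like four-carbon tether C1–C4 that links the dienophile carbon C10 to the diene terminus C5. The (E)-geometry of the enal places the formyl group and the C20 methyl cis (9R relative to 10S), the formyl-endo, tether-anti transition state gives the trans ring fusion (5S), and the absolute sense comes from the catalyst, which must shield the re face of C9 (formyl C–H···O binding model). The step needs endo over exo selectivity, si-face attack at C9 and a rate above the uncatalysed background: the sp-hybridised C8 removes the inside-substituent clash at the diene terminus, Lewis-acid activation reinforces the endo preference, and the low temperature suppresses the thermal pathway. The main risk is that the tether forces bond formation between the hindered C5 and C10 against the electronic bias of the 2-alkoxydiene.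

Step 7
Reactants: 12 (1R,4aS,8aS)-3-methoxy-5,5,8a-trimethyl-2-methylidene-1,2,4a,5,6,7,8,8a-octahydronaphthalene-1-carbaldehyde
Product: 13 (1R,4aS,8aS)-3-methoxy-5,5,8a-trimethyl-2-methylidene-1-[(1Z)-prop-1-en-1-yl]-1,2,4a,5,6,7,8,8a-octahydronaphthalene
Conditions: EtPPh3Br, KN(SiMe3)2, THF, −78 to 0 °C
Reagents that add atoms: ethyltriphenylphosphonium bromide, CC[P+](c1ccccc1)(c1ccccc1)c1ccccc1.[Br-]
Why: Wittig olefination with the non-stabilised, lithium-free ylide should give the (Z)-propenyl group through the kinetic cis-oxaphosphetane, and fast addition at −78 °C should outrun epimerisation or conjugation of the β,γ-unsaturated aldehyde at C9.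

Step 8
Reactants: 13 (1R,4aS,8aS)-3-methoxy-5,5,8a-trimethyl-2-methylidene-1-[(1Z)-prop-1-en-1-yl]-1,2,4a,5,6,7,8,8a-octahydronaphthalene
Product: 14 (4R,4aS,8aS)-4a,8,8-trimethyl-3-methylidene-4-[(1Z)-prop-1-en-1-yl]octahydronaphthalen-2(1H)-one
Conditions: oxalic acid (aq.), THF, 0 °C
Reagents that add atoms: water, O
Why: Acid hydrolysis of the 2-alkoxy-1,3-diene should proceed by kinetic protonation at C6, the site that gives the oxygen-stabilised cation at C7, so the enol ether is unmasked as the C7 ketone and C8=C17 stays exocyclic.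

Step 9
Reactants: 14 (4R,4aS,8aS)-4a,8,8-trimethyl-3-methylidene-4-[(1Z)-prop-1-en-1-yl]octahydronaphthalen-2(1H)-one
Product: 15 (2S,4R,4aS,8aS)-4a,8,8-trimethyl-3-methylidene-4-[(1Z)-prop-1-en-1-yl]decahydronaphthalen-2-ol
Conditions: NaBH4, CeCl3·7H2O, MeOH, −78 °C
Reagents that add atoms: none
Why: Luche reduction should add hydride 1,2 to the α-methylene ketone, and axial attack on the α face of the ring B chair gives the equatorial 7β alcohol (7S).

Step 10
Reactants: 15 (2S,4R,4aS,8aS)-4a,8,8-trimethyl-3-methylidene-4-[(1Z)-prop-1-en-1-yl]decahydronaphthalen-2-ol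
Product: 16 (2S,4R,4aS,8aS)-4-[(1S)-1-hydroperoxyprop-2-en-1-yl]-4a,8,8-trimethyl-3-methylidenedecahydronaphthalen-2-ol
Conditions: O2, hν (visible), tetraphenylporphyrin (cat.), CH2Cl2, −20 °C
Reagents that add atoms: dioxygen, O=O
Why: The Schenck ene reaction of singlet oxygen should take place at the (Z)-1,2-disubstituted alkene rather than at the less reactive, inductively deactivated 1,1-disubstituted C8=C17 bond; allylic 1,3-strain keeps C9–H in the alkene plane, so oxygen goes to C11 with abstraction of a methyl hydrogen, and the reagent enters on the face next to C8, away from the quaternary C10 and its axial methyl, which sets 11S.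

Step 11
Reactants: 17 4,4-dimethoxybutanenitrile
Product: 18 4,4-dimethoxybutanal
Conditions: i-Bu2AlH (1.1 equiv), CH2Cl2, −78 °C; aq. citric acid (5%), 0 °C
Reagents that add atoms: water, O
Why: Diisobutylaluminium hydride should add once to the nitrile, and the N-aluminio imine is hydrolysed in the mildly acidic work-up to the aldehyde without cleavage of the dimethyl acetal.

Step 12
Reactants: 18 4,4-dimethoxybutanal
Product: 19 4,4-dimethoxy-2-methylidenebutanal
Conditions: aq. HCHO, pyrrolidine (10 mol%), EtCO2H (10 mol%), i-PrOH, 45 °C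
Reagents that add atoms: formaldehyde, C=O
Why: Amine-catalysed α-methylenation (Mannich condensation of the enamine with formaldehyde, then β-elimination of the amine) should give the 2-substituted acrolein under conditions too mild to open the acetal.

Step 13
Reactants: 16 (2S,4R,4aS,8aS)-4-[(1S)-1-hydroperoxyprop-2-en-1-yl]-4a,8,8-trimethyl-3-methylidenedecahydronaphthalen-2-ol; 19 4,4-dimethoxy-2-methylidenebutanal
Product: 20 4-methoxy-2-methylidene-4-({(1S)-1-[(1R,3S,4aS,8aS)-3-hydroxy-5,5,8a-trimethyl-2-methylidenedecahydronaphthalen-1-yl]prop-2-en-1-yl}peroxy)butanal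
Conditions: pyridinium p-toluenesulfonate (10 mol%), 19 (3 equiv), CH2Cl2, 0 °C to rt, MeOH removed under reduced pressure
Reagents that add atoms: none
Why: In this acid-catalysed transacetalisation the hydroperoxide, the most nucleophilic oxygen present (α-effect), should capture the oxocarbenium ion formed from the dimethyl acetal to give the mixed methyl peroxyacetal as both C15 epimers, which converge in step 15.

Step 14
Reactants: 20 4-methoxy-2-methylidene-4-({(1S)-1-[(1R,3S,4aS,8aS)-3-hydroxy-5,5,8a-trimethyl-2-methylidenedecahydronaphthalen-1-yl]prop-2-en-1-yl}peroxy)butanal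
Product: 21 (7S)-7-[(1R,3S,4aS,8aS)-3-hydroxy-5,5,8a-trimethyl-2-methylidenedecahydronaphthalen-1-yl]-3-methoxy-4,7-dihydro-3H-1,2-dioxepine-5-carbaldehyde
Conditions: RuCl2(=CHPh)(H2IMes)(PCy3) (second-generation Grubbs catalyst, 10 mol%), CH2Cl2 (2 mM), 40 °C
Reagents that add atoms: none
Why: Ring-closing metathesis between the vinyl group and the 2-substituted acrolein olefin should close the seven-membered 1,2-dioxepine, with the ring holding C11 and C14 cis on the new trisubstituted C12=C13 bond; the dialkyl peroxide is tolerated and the hindered C8 methylene has no ring of workable size to close.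

Step 15
Reactants: 21 (7S)-7-[(1R,3S,4aS,8aS)-3-hydroxy-5,5,8a-trimethyl-2-methylidenedecahydronaphthalen-1-yl]-3-methoxy-4,7-dihydro-3H-1,2-dioxepine-5-carbaldehyde
Product: 22 (3R,7S)-3-hydroxy-7-[(1R,3S,4aS,8aS)-3-hydroxy-5,5,8a-trimethyl-2-methylidenedecahydronaphthalen-1-yl]-4,7-dihydro-3H-1,2-dioxepine-5-carbaldehyde
Conditions: HClO4 (cat.), THF/H2O, 0 °C to rt
Reagents that add atoms: water, O
Why: Acid-catalysed hydrolysis of the methyl peroxyacetal (loss of methanol, capture of water) should give the cyclic hemiperacetal, and ring–chain equilibration settles C15 on the more stable epimer.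

**Compound list**

1 | 2,2-dimethylpent-4-enal | C=CCC(C)(C)C=O | starting material
2 | (1E)-1-iodo-3,3-dimethylhexa-1,5-diene | C=CCC(C)(C)/C=C/I | intermediate
3 | methyl but-2-ynoate | CC#CC(=O)OC | starting material
4 | 9-[(5E)-6-iodo-4,4-dimethylhex-5-en-1-yl]-9-borabicyclo[3.3.1]nonane | I/C=C/C(C)(C)CCCB1C2CCCC1CCC2 | intermediate
5 | methyl (2E,8E)-9-iodo-3,7,7-trimethylnona-2,8-dienoate | COC(=O)/C=C(\C)CCCC(C)(C)/C=C/I | intermediate
6 | methoxyallene (1-methoxypropa-1,2-diene) | COC=C=C | starting material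
7 | 1-lithio-1-methoxypropa-1,2-diene | [Li]C(OC)=C=C | intermediate
8 | chloro(1-methoxypropa-1,2-dien-1-yl)zinc | Cl[Zn]C(OC)=C=C | intermediate
9 | methyl (2E,8E)-10-methoxy-3,7,7-trimethyldodeca-2,8,10,11-tetraenoate | COC(=O)/C=C(\C)CCCC(C)(C)/C=C/C(OC)=C=C | intermediate
10 | (2E,8E)-10-methoxy-3,7,7-trimethyldodeca-2,8,10,11-tetraen-1-ol | OC/C=C(\C)CCCC(C)(C)/C=C/C(OC)=C=C | intermediate
11 | (2E,8E)-10-methoxy-3,7,7-trimethyldodeca-2,8,10,11-tetraenal | O=C/C=C(\C)CCCC(C)(C)/C=C/C(OC)=C=C | intermediate
12 | (1R,4aS,8aS)-3-methoxy-5,5,8a-trimethyl-2-methylidene-1,2,4a,5,6,7,8,8a-octahydronaphthalene-1-carbaldehyde | C=C1[C@H](C=O)[C@@]2(C)CCCC(C)(C)[C@@H]2C=C1OC | intermediate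
13 | (1R,4aS,8aS)-3-methoxy-5,5,8a-trimethyl-2-methylidene-1-[(1Z)-prop-1-en-1-yl]-1,2,4a,5,6,7,8,8a-octahydronaphthalene | C=C1[C@H](/C=C\C)[C@@]2(C)CCCC(C)(C)[C@@H]2C=C1OC | intermediate
14 | (4R,4aS,8aS)-4a,8,8-trimethyl-3-methylidene-4-[(1Z)-prop-1-en-1-yl]octahydronaphthalen-2(1H)-one | C=C1[C@H](/C=C\C)[C@@]2(C)CCCC(C)(C)[C@@H]2CC1=O | intermediate
15 | (2S,4R,4aS,8aS)-4a,8,8-trimethyl-3-methylidene-4-[(1Z)-prop-1-en-1-yl]decahydronaphthalen-2-ol | C=C1[C@H](/C=C\C)[C@@]2(C)CCCC(C)(C)[C@@H]2C[C@@H]1O | intermediate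
16 | (2S,4R,4aS,8aS)-4-[(1S)-1-hydroperoxyprop-2-en-1-yl]-4a,8,8-trimethyl-3-methylidenedecahydronaphthalen-2-ol | C=C1[C@H]([C@@H](OO)C=C)[C@@]2(C)CCCC(C)(C)[C@@H]2C[C@@H]1O | intermediate
17 | 4,4-dimethoxybutanenitrile | COC(OC)CCC#N | starting material
18 | 4,4-dimethoxybutanal | COC(OC)CCC=O | intermediate
19 | 4,4-dimethoxy-2-methylidenebutanal | COC(OC)CC(=C)C=O | intermediate
20 | 4-methoxy-2-methylidene-4-({(1S)-1-[(1R,3S,4aS,8aS)-3-hydroxy-5,5,8a-trimethyl-2-methylidenedecahydronaphthalen-1-yl]prop-2-en-1-yl}peroxy)butanal (both epimers at the acetal carbon) | C=C1[C@H]([C@H](C=C)OOC(OC)CC(=C)C=O)[C@@]2(C)CCCC(C)(C)[C@@H]2C[C@@H]1O | intermediate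
21 | (7S)-7-[(1R,3S,4aS,8aS)-3-hydroxy-5,5,8a-trimethyl-2-methylidenedecahydronaphthalen-1-yl]-3-methoxy-4,7-dihydro-3H-1,2-dioxepine-5-carbaldehyde (both epimers at C3 of the dioxepine) | C=C1[C@H]([C@@H]2C=C(C=O)CC(OC)OO2)[C@@]2(C)CCCC(C)(C)[C@@H]2C[C@@H]1O | intermediate
22 | (3R,7S)-3-hydroxy-7-[(1R,3S,4aS,8aS)-3-hydroxy-5,5,8a-trimethyl-2-methylidenedecahydronaphthalen-1-yl]-4,7-dihydro-3H-1,2-dioxepine-5-carbaldehyde (CNP0269954.2) | C=C1[C@H]([C@@H]2C=C(C=O)C[C@H](O)OO2)[C@@]2(C)CCCC(C)(C)[C@@H]2C[C@@H]1O | target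

**Step count.** Total: 15 steps. Longest linear sequence: 13 steps (steps 1 to 10, then 13 to 15); steps 11 and 12 make the side-chain partner 19.

**Steps most likely to fail**

1. Step 6. The cycloaddition may be slow, because the tether enforces the regiochemistry that is electronically disfavoured for a 2-alkoxydiene and joins two hindered carbons. The cationic catalyst may also attack the allenyl enol ether before cycloaddition, or facial and endo/exo control may be incomplete. Fallback (from 9, back at 12): a covalently bound oxazolidinone auxiliary replaces the catalyst. Ester 9 is saponified (LiOH, THF/H2O, rt) to (2E,8E)-10-methoxy-3,7,7-trimethyldodeca-2,8,10,11-tetraenoic acid F1. PivCl/Et3N converts it into the mixed pivalic anhydride F2, which acylates (S)-4-benzyl-2-oxazolidinone (LiCl, Et3N, THF) to give the N-enoyl oxazolidinone F3. Me2AlCl (1.4 equiv, CH2Cl2, −30 °C) should chelate both carbonyl groups, hold the enoyl unit s-cis and leave only the C9 si face open, opposite the benzyl group, so the auxiliary-controlled intramolecular Diels–Alder reaction should give the trans-fused cycloadduct imide F4. LiBH4 (THF/MeOH, 0 °C) releases the primary alcohol F5 and the auxiliary, and Dess–Martin periodinane buffered with NaHCO3 oxidises F5 to aldehyde 12.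

2. Step 10. Singlet oxygen may be consumed in part by the C8=C17 bond, or poor facial discrimination at the propenyl group may give both C11 epimers. Fallback (from 14, back at 21): the oxygenation is moved to the enone, whose C8=C17 bond is conjugated to the C7 ketone and inert to the electrophilic oxidant. Photooxygenation of 14 (O2, hν, tetraphenylporphyrin) should give the hydroperoxy enone F6. Transacetalisation with 19 (pyridinium p-toluenesulfonate) gives the peroxyacetal F7, and ring-closing metathesis gives the keto aldehyde F8. Luche reduction (NaBH4, CeCl3·7H2O, MeOH, −78 °C) then reduces both the C7 ketone and the C16 aldehyde to the diol F9, and TEMPO/PhI(OAc)2 reoxidises only the primary allylic alcohol to give 21.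

3. Step 14. The ruthenium carbene may be destroyed by the peroxide, or ring closure onto the electron-poor 1,1-disubstituted olefin may be slower than catalyst decay. Fallback (from 16, back at 22): the ring is closed by hemiperacetal formation instead of by metathesis. Both the hydroperoxide and the C7 hydroxyl of 16 are silylated (Et3SiCl, imidazole, DMF) to the bis(triethylsilyl) derivative F10. Cross-metathesis with an excess of 19 (RuCl2(=CH-C6H4-2-Oi-Pr)(H2IMes), the phosphine-free second-generation Hoveyda–Grubbs catalyst, CH2Cl2, 40 °C) should give the (E)-enal F11. Aqueous HF in MeCN then removes both silyl groups and the dimethyl acetal, and the freed C11 hydroperoxide adds to the C15 aldehyde to give 22 directly.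

Further compounds
F1 | step 6 | (2E,8E)-10-methoxy-3,7,7-trimethyldodeca-2,8,10,11-tetraenoic acid | OC(=O)/C=C(\C)CCCC(C)(C)/C=C/C(OC)=C=C
F2 | step 6 | 2,2-dimethylpropanoic (2E,8E)-10-methoxy-3,7,7-trimethyldodeca-2,8,10,11-tetraenoic anhydride | CC(C)(C)C(=O)OC(=O)/C=C(\C)CCCC(C)(C)/C=C/C(OC)=C=C
F3 | step 6 | (4S)-4-benzyl-3-[(2E,8E)-10-methoxy-3,7,7-trimethyldodeca-2,8,10,11-tetraenoyl]-1,3-oxazolidin-2-one | O=C(/C=C(\C)CCCC(C)(C)/C=C/C(OC)=C=C)N1[C@@H](Cc2ccccc2)COC1=O
F4 | step 6 | (4S)-4-benzyl-3-{[(1R,4aS,8aS)-3-methoxy-5,5,8a-trimethyl-2-methylidene-1,2,4a,5,6,7,8,8a-octahydronaphthalen-1-yl]carbonyl}-1,3-oxazolidin-2-one | C=C1[C@H](C(=O)N3[C@@H](Cc4ccccc4)COC3=O)[C@@]2(C)CCCC(C)(C)[C@@H]2C=C1OC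
F5 | step 6 | [(1R,4aS,8aS)-3-methoxy-5,5,8a-trimethyl-2-methylidene-1,2,4a,5,6,7,8,8a-octahydronaphthalen-1-yl]methanol | C=C1[C@H](CO)[C@@]2(C)CCCC(C)(C)[C@@H]2C=C1OC
F6 | step 10 | (4R,4aS,8aS)-4-[(1S)-1-hydroperoxyprop-2-en-1-yl]-4a,8,8-trimethyl-3-methylideneoctahydronaphthalen-2(1H)-one | C=C1[C@H]([C@@H](OO)C=C)[C@@]2(C)CCCC(C)(C)[C@@H]2CC1=O
F7 | step 10 | 4-methoxy-2-methylidene-4-({(1S)-1-[(1R,4aS,8aS)-5,5,8a-trimethyl-2-methylidene-3-oxodecahydronaphthalen-1-yl]prop-2-en-1-yl}peroxy)butanal | C=C1[C@H]([C@H](C=C)OOC(OC)CC(=C)C=O)[C@@]2(C)CCCC(C)(C)[C@@H]2CC1=O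
F8 | step 10 | (7S)-3-methoxy-7-[(1R,4aS,8aS)-5,5,8a-trimethyl-2-methylidene-3-oxodecahydronaphthalen-1-yl]-4,7-dihydro-3H-1,2-dioxepine-5-carbaldehyde | C=C1[C@H]([C@@H]2C=C(C=O)CC(OC)OO2)[C@@]2(C)CCCC(C)(C)[C@@H]2CC1=O
F9 | step 10 | (2S,4R,4aS,8aS)-4-[(7S)-5-(hydroxymethyl)-3-methoxy-4,7-dihydro-3H-1,2-dioxepin-7-yl]-4a,8,8-trimethyl-3-methylidenedecahydronaphthalen-2-ol | C=C1[C@H]([C@@H]2C=C(CO)CC(OC)OO2)[C@@]2(C)CCCC(C)(C)[C@@H]2C[C@@H]1O
F10 | step 14 | triethyl({(2S,4R,4aS,8aS)-4a,8,8-trimethyl-3-methylidene-4-[(1S)-1-(triethylsilylperoxy)prop-2-en-1-yl]decahydronaphthalen-2-yl}oxy)silane | C=C1[C@H]([C@@H](OO[Si](CC)(CC)CC)C=C)[C@@]2(C)CCCC(C)(C)[C@@H]2C[C@@H]1O[Si](CC)(CC)CC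
F11 | step 14 | (2E,4S)-2-(2,2-dimethoxyethyl)-4-(triethylsilylperoxy)-4-{(1R,3S,4aS,8aS)-5,5,8a-trimethyl-2-methylidene-3-[(triethylsilyl)oxy]decahydronaphthalen-1-yl}but-2-enal | C=C1[C@H]([C@@H](OO[Si](CC)(CC)CC)/C=C(/C=O)CC(OC)OC)[C@@]2(C)CCCC(C)(C)[C@@H]2C[C@@H]1O[Si](CC)(CC)CC
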